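## Retrosynthetic overview

1. Target ← desilylation, methyl cross-coupling at the ring A enol triflate, Markovnikov hydration of a ring B exocyclic alkene, and methylenation of a cis-octalone.
2. cis-Octalone ← enantioselective Diels–Alder reaction that builds ring A (cyclohexene) onto purchased ring B (4,4-dimethylcyclohexenone), using a 2-silyloxydiene that already carries rings C and D.
3. Silyloxydiene ← vinyl ketone ← radical conjugate addition of a neopentyl-type iodide to an acrylamide, then vinyl Grignard.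
4. Iodide ← key step: diepoxyfarnesyl acetate closes oxepane ring D, cyclohexane ring C and a transient dioxanylium ring in one operation; the acetate delivers the tertiary C–O bond.
5. Ring order: D and C together (plus the transient ring), then A onto B; the diepoxide comes from farnesyl acetate by Shi epoxidation.

Assumption: the L-fructose-derived Shi ketone is purchased, and the (S)-oxazaborolidinium catalyst in step 7 is assigned from the α-C–H···O binding model for cyclic enones; the mirror-image catalyst is used if the facial sense proves opposite.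

Locants: the right half is numbered as decahydro-1-benzoxepine (O1, C2 gem-dimethyl, C3 carbinol, C5a angular methyl, C6 side-chain carbon, C7 tertiary carbinol, C9a). The left half is numbered as octahydronaphthalene throughout as in compound 12 (C1 ketone/carbinol, C4 gem-dimethyl, C4a, C5 side-chain carbon, C6, C7, C8, C8a).

## Route

Step 1
Reactants: 1 (2E,6E)-farnesyl acetate
Product: 2 (2E,6S,7S,10S)-6,7:10,11-diepoxy-3,7,11-trimethyldodec-2-en-1-yl acetate
Conditions: ent-Shi ketone (L-fructose-derived, 0.6 equiv), Oxone (2KHSO5·KHSO4·K2SO4), K2CO3, Bu4NHSO4, Na2B4O7 buffer, MeCN/DMM/H2O, 0 °C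
Reagents that add atoms: potassium peroxymonosulfate, [K+].[O-]S(=O)(=O)OO
Why: Shi asymmetric epoxidation; the chiral dioxirane gives the (S,S)-epoxides at the two electron-rich trisubstituted alkenes, while the 2,3-alkene is deactivated by the allylic acetate.

Step 2
Reactants: 2 (2E,6S,7S,10S)-6,7:10,11-diepoxyfarnesyl acetate
Product: 5 (3S,5aS,6R,7S,9aS)-6-(hydroxymethyl)-2,2,5a,7-tetramethyl-3-(triethylsilyloxy)decahydro-1-benzoxepin-7-ol, via dioxanylium triflate 3 (not isolated), via hydroxy acetate 4 (not isolated)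
Conditions: TESOTf (1.5 equiv), 2,6-di-tert-butyl-4-methylpyridine, CH2Cl2, −78 °C; sat. aq NaHCO3; then K2CO3, MeOH, rt
Reagents that add atoms: triethylsilyl triflate, CC[Si](CC)(CC)OS(=O)(=O)C(F)(F)F; water, O (its oxygen stays only in intermediate 4)
Why: Proposed new method: the silyl triflate activates the terminal epoxide, the 6,7-epoxide oxygen opens it at the tertiary carbon to an oxepane-fused epoxonium ion, the (E)-2,3-alkene attacks C7 with inversion through a chair transition state, and the acetate carbonyl oxygen closes onto the developing C3 cation anti to the new C–C bond as a six-membered dioxanylium ion, so the trans C/D fusion, the equatorial C6 arm and the equatorial C7–O bond are set relative to the epoxide centres, and hydrolysis then methanolysis free both hydroxyls; the closest known reactions are the silyl-triflate-promoted tandem oxa-/carbacyclisation of polyepoxides and the acetate-assisted superacid cyclisation of farnesyl acetate to drimane-8,11-diol monoacetate.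

Step 3
Reactants: 5 silyl ether diol
Product: 6 (3S,5aS,6S,7S,9aS)-6-(iodomethyl)-2,2,5a,7-tetramethyl-3-(triethylsilyloxy)decahydro-1-benzoxepin-7-ol
Conditions: I2, PPh3, imidazole, toluene/MeCN, 0 → 40 °C
Reagents that add atoms: iodine, II
Why: Appel-type iodination; only the primary hydroxyl forms the alkoxyphosphonium ion and is displaced by iodide, and no stereocentre is touched.

Step 4
Reactants: 6 iodide; 7 N-methoxy-N-methylacrylamide
Product: 8 4-[(3S,5aS,6S,7S,9aS)-7-hydroxy-2,2,5a,7-tetramethyl-3-(triethylsilyloxy)decahydro-1-benzoxepin-6-yl]-N-methoxy-N-methylbutanamide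
Conditions: (Me3Si)3SiH, AIBN (cat.), 7 (4 equiv), toluene, 80 °C
Reagents that add atoms: none
Why: Giese radical conjugate addition; the primary radical from the hindered iodide is insensitive to the neopentyl-type environment, adds to the acrylamide β-carbon and is reduced by the silane, leaving all stereocentres untouched.

Step 5
Reactants: 8 Weinreb amide
Product: 9 6-[(3S,5aS,6S,7S,9aS)-7-hydroxy-2,2,5a,7-tetramethyl-3-(triethylsilyloxy)decahydro-1-benzoxepin-6-yl]hex-1-en-3-one
Conditions: CH2=CHMgBr (3 equiv), THF, −78 → 0 °C; inverse quench into cold aq NH4Cl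
Reagents that add atoms: vinylmagnesium bromide, C=C[Mg]Br
Why: Weinreb ketone synthesis; the chelated tetrahedral intermediate prevents over-addition and releases the vinyl ketone on quench.

Step 6
Reactants: 9 vinyl ketone
Product: 10 (3S,5aS,6S,7S,9aS)-2,2,5a,7-tetramethyl-3,7-bis(triethylsilyloxy)-6-[(3Z)-4-(triethylsilyloxy)hexa-3,5-dien-1-yl]decahydro-1-benzoxepine
Conditions: TESOTf (3 equiv), Et3N (5 equiv), CH2Cl2, −78 → 0 °C
Reagents that add atoms: triethylsilyl triflate, CC[Si](CC)(CC)OS(=O)(=O)C(F)(F)F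
Why: Soft enolisation of the alkyl vinyl ketone at the α′-methylene gives the (Z)-2-silyloxydiene, and the tertiary hydroxyl is silylated in the same operation.

Step 7
Reactants: 10 silyloxydiene; 11 4,4-dimethylcyclohex-2-en-1-one
Product: 12 (4aR,5S,8aS)-4,4-dimethyl-5-{2-[(3S,5aS,6S,7S,9aS)-2,2,5a,7-tetramethyl-3,7-bis(triethylsilyloxy)decahydro-1-benzoxepin-6-yl]ethyl}-6-(triethylsilyloxy)-3,4,4a,5,8,8a-hexahydronaphthalen-1(2H)-one
Conditions: (S)-o-tolyl-CBS oxazaborolidine (20 mol %), Tf2NH (18 mol %), 11 (3 equiv), CH2Cl2, −78 → −40 °C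
Reagents that add atoms: none
Why: Catalytic enantioselective Diels–Alder reaction; the silyloxy group directs its enol-ether carbon to the enone β-carbon, endo addition of the (Z)-diene gives the cis ring fusion with the hydrogens at C4a, C5 and C8a on one face, and the chiral oxazaborolidinium ion exposes the Re face at C3 of the enone so the left-half configuration is set independently of the remote right half.

Step 8
Reactants: 12 cis-octalone
Product: 13 (4aS,5S,8aS)-4,4-dimethyl-1-methylidene-5-{2-[right-half bis(triethylsilyl ether) as in 12]ethyl}-6-(triethylsilyloxy)-1,2,3,4,4a,5,8,8a-octahydronaphthalene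
Conditions: Cp2TiMe2 (tetravalent titanium, 3 equiv), toluene/THF, 65 °C, dark
Reagents that add atoms: dimethyltitanocene, [CH3-].[CH3-].[Ti+4].c1cc[cH-]c1.c1cc[cH-]c1
Why: Petasis methylenation; the non-basic titanium carbene converts the hindered ketone to the exocyclic alkene without epimerising the adjacent C8a centre.

Step 9
Reactants: 13 silyl enol ether
Product: 14 (4aS,5S,8aS)-4,4-dimethyl-1-methylidene-5-{2-[right-half bis(triethylsilyl ether)]ethyl}-1,2,3,4,4a,5,8,8a-octahydronaphthalen-6-yl trifluoromethanesulfonate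
Conditions: CsF, PhNTf2, DME, rt
Reagents that add atoms: N-phenylbis(trifluoromethanesulfonimide), O=S(=O)(N(c1ccccc1)S(=O)(=O)C(F)(F)F)C(F)(F)F
Why: Fluoride-induced conversion of the silyl enol ether into the enol triflate; the alkene position fixed by the Diels–Alder reaction is kept and no stereocentre is involved.

Step 10
Reactants: 14 enol triflate
Product: 15 (1S,4aS,5S,8aS)-1-hydroxy-1,4,4-trimethyl-5-{2-[right-half bis(triethylsilyl ether)]ethyl}-1,2,3,4,4a,5,8,8a-octahydronaphthalen-6-yl trifluoromethanesulfonate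
Conditions: Co(acac)2 (divalent cobalt, 20 mol %), PhSiH3, O2 (1 atm), THF, rt
Reagents that add atoms: dioxygen, O=O
Why: Mukaiyama hydration (hydrogen-atom transfer, Markovnikov); the tertiary C1 radical captures oxygen from the convex face of the cis-fused bicycle, giving the (1S) alcohol with OH cis to H8a, while the electron-poor enol triflate does not react.

Step 11
Reactants: 15 tertiary alcohol
Product: 16 (1S,4aR,5S,8aS)-1,4,4,6-tetramethyl-5-{2-[(3S,5aS,6S,7S,9aS)-2,2,5a,7-tetramethyl-3,7-bis(triethylsilyloxy)decahydro-1-benzoxepin-6-yl]ethyl}-1,2,3,4,4a,5,8,8a-octahydronaphthalen-1-ol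
Conditions: MeMgBr (4 equiv), Fe(acac)3 (trivalent iron, 10 mol %), THF/NMP, −30 → 0 °C
Reagents that add atoms: methylmagnesium bromide, C[Mg]Br
Why: Iron-catalysed Kumada-type cross-coupling of the enol triflate installs the C6 methyl with retention of the alkene position; the free hydroxyl only consumes one equivalent of Grignard.

Step 12
Reactants: 16 bis(triethylsilyl) ether
Product: 17 target
Conditions: HF·pyridine, pyridine, THF, 0 °C → rt
Reagents that add atoms: none
Why: Fluoride-mediated cleavage of the secondary and tertiary triethylsilyl ethers under buffered conditions that leave the tertiary alcohols and the trisubstituted alkene intact.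

## Compound list

1 | (2E,6E)-farnesyl acetate | CC(=O)OC/C=C(\C)CC/C=C(\C)CCC=C(C)C | starting material
2 | (2E,6S,7S,10S)-6,7:10,11-diepoxy-3,7,11-trimethyldodec-2-en-1-yl acetate | CC(=O)OC/C=C(\C)CC[C@@H]1O[C@@]1(C)CC[C@@H]1OC1(C)C | intermediate
3 | tricyclic 2-methyl-1,3-dioxan-2-ylium triflate (acetate oxygens bridge C7 and the C6 methylene; C3 triethylsilyl ether) | C[C+]1OC[C@H]2[C@]3(C)CC[C@H](O[Si](CC)(CC)CC)C(C)(C)O[C@H]3CC[C@]2(C)O1.[O-]S(=O)(=O)C(F)(F)F | intermediate (not isolated)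
4 | [(3S,5aS,6R,7S,9aS)-7-hydroxy-2,2,5a,7-tetramethyl-3-(triethylsilyloxy)decahydro-1-benzoxepin-6-yl]methyl acetate | CC(=O)OC[C@H]1[C@]3(C)CC[C@H](O[Si](CC)(CC)CC)C(C)(C)O[C@H]3CC[C@]1(C)O | intermediate (not isolated)
5 | (3S,5aS,6R,7S,9aS)-6-(hydroxymethyl)-2,2,5a,7-tetramethyl-3-(triethylsilyloxy)decahydro-1-benzoxepin-7-ol | OC[C@H]1[C@]3(C)CC[C@H](O[Si](CC)(CC)CC)C(C)(C)O[C@H]3CC[C@]1(C)O | intermediate
6 | (3S,5aS,6S,7S,9aS)-6-(iodomethyl)-2,2,5a,7-tetramethyl-3-(triethylsilyloxy)decahydro-1-benzoxepin-7-ol | IC[C@H]1[C@]3(C)CC[C@H](O[Si](CC)(CC)CC)C(C)(C)O[C@H]3CC[C@]1(C)O | intermediate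
7 | N-methoxy-N-methylacrylamide | C=CC(=O)N(C)OC | starting material
8 | 4-[(3S,5aS,6S,7S,9aS)-7-hydroxy-2,2,5a,7-tetramethyl-3-(triethylsilyloxy)decahydro-1-benzoxepin-6-yl]-N-methoxy-N-methylbutanamide | CON(C)C(=O)CCC[C@H]1[C@]3(C)CC[C@H](O[Si](CC)(CC)CC)C(C)(C)O[C@H]3CC[C@]1(C)O | intermediate
9 | 6-[(3S,5aS,6S,7S,9aS)-7-hydroxy-2,2,5a,7-tetramethyl-3-(triethylsilyloxy)decahydro-1-benzoxepin-6-yl]hex-1-en-3-one | C=CC(=O)CCC[C@H]1[C@]3(C)CC[C@H](O[Si](CC)(CC)CC)C(C)(C)O[C@H]3CC[C@]1(C)O | intermediate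
10 | (3S,5aS,6S,7S,9aS)-2,2,5a,7-tetramethyl-3,7-bis(triethylsilyloxy)-6-[(3Z)-4-(triethylsilyloxy)hexa-3,5-dien-1-yl]decahydro-1-benzoxepine | C=C/C(O[Si](CC)(CC)CC)=C/CC[C@H]1[C@]3(C)CC[C@H](O[Si](CC)(CC)CC)C(C)(C)O[C@H]3CC[C@]1(C)O[Si](CC)(CC)CC | intermediate
11 | 4,4-dimethylcyclohex-2-en-1-one | CC1(C)CCC(=O)C=C1 | starting material
12 | (4aR,5S,8aS)-4,4-dimethyl-5-{2-[(3S,5aS,6S,7S,9aS)-2,2,5a,7-tetramethyl-3,7-bis(triethylsilyloxy)decahydro-1-benzoxepin-6-yl]ethyl}-6-(triethylsilyloxy)-3,4,4a,5,8,8a-hexahydronaphthalen-1(2H)-one | CC[Si](CC)(CC)OC1=CC[C@H]2[C@@H]([C@@H]1CC[C@H]1[C@]3(C)CC[C@H](O[Si](CC)(CC)CC)C(C)(C)O[C@H]3CC[C@]1(C)O[Si](CC)(CC)CC)C(C)(C)CCC2=O | intermediate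
13 | (4aS,5S,8aS)-1-methylidene analogue of 12 (C1 exocyclic alkene, C6 silyl enol ether) | CC[Si](CC)(CC)OC1=CC[C@H]2[C@@H]([C@@H]1CC[C@H]1[C@]3(C)CC[C@H](O[Si](CC)(CC)CC)C(C)(C)O[C@H]3CC[C@]1(C)O[Si](CC)(CC)CC)C(C)(C)CCC2=C | intermediate
14 | (4aS,5S,8aS)-1-methylidene C6 enol trifluoromethanesulfonate | FC(F)(F)S(=O)(=O)OC1=CC[C@H]2[C@@H]([C@@H]1CC[C@H]1[C@]3(C)CC[C@H](O[Si](CC)(CC)CC)C(C)(C)O[C@H]3CC[C@]1(C)O[Si](CC)(CC)CC)C(C)(C)CCC2=C | intermediate
15 | (1S,4aS,5S,8aS)-1-hydroxy-1,4,4-trimethyl C6 enol trifluoromethanesulfonate | FC(F)(F)S(=O)(=O)OC1=CC[C@H]2[C@@H]([C@@H]1CC[C@H]1[C@]3(C)CC[C@H](O[Si](CC)(CC)CC)C(C)(C)O[C@H]3CC[C@]1(C)O[Si](CC)(CC)CC)C(C)(C)CC[C@]2(C)O | intermediate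
16 | 3,7-bis(triethylsilyl) ether of the target on the benzoxepine oxygens | CC1=CC[C@H]2[C@@H]([C@@H]1CC[C@H]1[C@]3(C)CC[C@H](O[Si](CC)(CC)CC)C(C)(C)O[C@H]3CC[C@]1(C)O[Si](CC)(CC)CC)C(C)(C)CC[C@]2(C)O | intermediate
17 | (1S,4aR,5S,8aS)-5-{2-[(3S,5aS,6S,7S,9aS)-3,7-dihydroxy-2,2,5a,7-tetramethyldecahydro-1-benzoxepin-6-yl]ethyl}-1,4,4,6-tetramethyl-1,2,3,4,4a,5,8,8a-octahydronaphthalen-1-ol | CC1=CC[C@H]2[C@@H]([C@@H]1CC[C@H]1[C@]3(C)CC[C@H](O)C(C)(C)O[C@H]3CC[C@]1(C)O)C(C)(C)CC[C@]2(C)O | target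

## Step count and risks

Total step count: 12. Longest linear sequence: 12 (from 1; compounds 7 and 11 are bought).

Steps most likely to fail:

Step 2. The acetate-bearing alkene is a weak π-nucleophile, so the epoxonium ion may collapse by elimination before the third ring closes. The fallback sets out from 2 and replaces the reversible acetate participation by an irreversible carbonate termination. K2CO3/MeOH gives (2E,6S,7S,10S)-6,7:10,11-diepoxy-3,7,11-trimethyldodec-2-en-1-ol F1. Boc2O with N-methylimidazole gives its tert-butyl carbonate F2. TESOTf with the hindered pyridine base at −78 °C closes the rings with loss of isobutene to the tricyclic cyclic carbonate F3. K2CO3/MeOH then opens the carbonate and the route is rejoined at 5.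

Step 7. The enone β-carbon sits next to a quaternary centre and must bond to a substituted diene terminus, so the cycloaddition may be slow or poorly face-selective. The fallback sets out from 11 and uses a more electrophilic, later-defunctionalised dienophile. Br2 then Et3N gives 2-bromo-4,4-dimethylcyclohex-2-en-1-one F4. This adds diene 10 under oxazaborolidinium catalysis (o-tolyl-CBS, Tf2NH) to the (4aS,5S,8aR)-8a-bromo adduct F5, the catalyst enantiomer that gives this adduct being chosen by trial. Bu3SnH/AIBN replaces bromine by hydrogen from the convex face and the route is rejoined at 12.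

Step 10. Oxygen capture by the C1 radical may be poorly face-selective, and hydroperoxide or ketone by-products are possible. The fallback sets out from 14 and sets the tertiary C–O bond by osmylation instead. OsO4 (cat.)/NMO dihydroxylates the exocyclic alkene from the convex face to the (1S)-1-hydroxy-1-(hydroxymethyl) diol F6. I2/PPh3/imidazole converts the primary hydroxyl to the (1S)-1-hydroxy-1-(iodomethyl) compound F7. Bu3SnH/AIBN reduces the C–I bond and the route is rejoined at 15.

## Further compounds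

F1 | step 2 | (2E,6S,7S,10S)-6,7:10,11-diepoxy-3,7,11-trimethyldodec-2-en-1-ol | OC/C=C(\C)CC[C@@H]1O[C@@]1(C)CC[C@@H]1OC1(C)C
F2 | step 2 | tert-butyl (2E,6S,7S,10S)-6,7:10,11-diepoxy-3,7,11-trimethyldodec-2-en-1-yl carbonate | CC(C)(C)OC(=O)OC/C=C(\C)CC[C@@H]1O[C@@]1(C)CC[C@@H]1OC1(C)C
F3 | step 2 | tricyclic cyclic carbonate bridging the C7 oxygen and the C6 methylene oxygen, C3 triethylsilyl ether | O=C1OC[C@H]2[C@]3(C)CC[C@H](O[Si](CC)(CC)CC)C(C)(C)O[C@H]3CC[C@]2(C)O1
F4 | step 7 | 2-bromo-4,4-dimethylcyclohex-2-en-1-one | CC1(C)CCC(=O)C(Br)=C1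
F5 | step 7 | (4aS,5S,8aR)-8a-bromo analogue of 12 | CC[Si](CC)(CC)OC1=CC[C@@]2(Br)[C@@H]([C@@H]1CC[C@H]1[C@]3(C)CC[C@H](O[Si](CC)(CC)CC)C(C)(C)O[C@H]3CC[C@]1(C)O[Si](CC)(CC)CC)C(C)(C)CCC2=O
F6 | step 10 | (1S,4aS,5S,8aS)-1-hydroxy-1-(hydroxymethyl) analogue of 15 | FC(F)(F)S(=O)(=O)OC1=CC[C@H]2[C@@H]([C@@H]1CC[C@H]1[C@]3(C)CC[C@H](O[Si](CC)(CC)CC)C(C)(C)O[C@H]3CC[C@]1(C)O[Si](CC)(CC)CC)C(C)(C)CC[C@]2(CO)O
F7 | step 10 | (1S,4aS,5S,8aS)-1-hydroxy-1-(iodomethyl) analogue of 15 | FC(F)(F)S(=O)(=O)OC1=CC[C@H]2[C@@H]([C@@H]1CC[C@H]1[C@]3(C)CC[C@H](O[Si](CC)(CC)CC)C(C)(C)O[C@H]3CC[C@]1(C)O[Si](CC)(CC)CC)C(C)(C)CC[C@]2(CI)O
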